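**Plan**

- Retrosynthesis (indene numbering): the cyclohexene C3a–C4–C5–C6=C7–C7a has its only C=C opposite the C3a–C4 bond, a carboxyl on C4, and a three-atom bridge C3=C2–C1 from C3a to C7a. This is an intramolecular Diels–Alder retron, so C4–C5 and C3a–C7a are cut together, giving an acyclic (2E,4Z,7E,9E,11E)-pentaenoate with one stereocentre.
- The pentaenoate (chain numbering) is cut at C3–C4 (Negishi coupling), at C4=C5 (iodo-Wittig), and at C7=C8, C8–C9 and C8–ethyl (dibromoolefination, then two stereospecific couplings). This leads back to methyl (R)-3-hydroxy-2-methylpropanoate, cinnamaldehyde and (E)-3-iodo-2-methylacrylic acid.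
- Forward: the chain grows outward from the stereocentre, dienoate arm first, triene arm second. No ring exists before the key step, which closes the cyclopentene (C1, C2, C3, C3a, C7a) through the C3a–C7a bond together with the cyclohexene; nothing is cyclised afterwards.
- Stereochemistry: C1 comes from the chiral-pool ester. C3a, C4, C5 and C7a are set in the cycloaddition by the alkene geometries, the endo ester and allylic strain at C1.
- All alkene geometries come from stereospecific olefination and cross-coupling.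

Key step: step 13

Assumption: (2E)-3-iodo-2-methylprop-2-enoic acid is taken as a catalogue compound (it is otherwise one step from diethyl methylmalonate and iodoform).

**Step 1**
Reactants: 1 methyl (2R)-3-hydroxy-2-methylpropanoate
Product: 2 methyl (2R)-3-[(tert-butyldimethylsilyl)oxy]-2-methylpropanoate
Conditions: TBSCl, imidazole, CH2Cl2, 0 °C to rt
Reagents that add atoms: tert-butyl(chloro)dimethylsilane, CC(C)(C)[Si](C)(C)Cl
Why: Silyl ether protection of the primary alcohol, which leaves untouched the stereocentre that becomes C1 of the target.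

**Step 2**
Reactants: 2 methyl (2R)-3-[(tert-butyldimethylsilyl)oxy]-2-methylpropanoate
Product: 3 (2R)-3-[(tert-butyldimethylsilyl)oxy]-2-methylpropanal
Conditions: DIBAL-H (1.05 equiv), CH2Cl2, −78 °C; aqueous potassium sodium tartrate
Reagents that add atoms: none
Why: Partial ester reduction through the aluminium hemiacetal that is stable at −78 °C; aldehydes of this type keep their configuration when used cold and without delay.

**Step 3**
Reactants: 3 (2R)-3-[(tert-butyldimethylsilyl)oxy]-2-methylpropanal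
Product: 4 tert-butyl{[(2S,3Z)-4-iodo-2-methylhex-3-en-1-yl]oxy}dimethylsilane
Conditions: n-PrPPh3Br, n-BuLi, THF, 0 °C; I2, −78 °C; NaHMDS, −20 °C; then 3, −78 to −20 °C
Reagents that add atoms: propyltriphenylphosphonium bromide, CCC[P+](c1ccccc1)(c1ccccc1)c1ccccc1.[Br-]; iodine, II
Why: Stork–Zhao iodo-Wittig olefination, in which kinetic oxaphosphetane formation places iodine cis to the chain and so fixes the later (4Z) geometry (the descriptor at the stereocentre changes only because the CIP priorities change).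

**Step 4**
Reactants: 5 (2E)-3-iodo-2-methylprop-2-enoic acid
Product: 6 2-(trimethylsilyl)ethyl (2E)-3-iodo-2-methylprop-2-enoate
Conditions: 2-(trimethylsilyl)ethanol, DCC, DMAP (cat.), CH2Cl2, 0 °C to rt
Reagents that add atoms: 2-(trimethylsilyl)ethanol, C[Si](C)(C)CCO
Why: Steglich esterification; this ester is later cleaved at silicon by fluoride, so its removal does not depend on access to the hindered carbonyl group of the cycloadduct.

**Step 5**
Reactants: 4 tert-butyl{[(2S,3Z)-4-iodo-2-methylhex-3-en-1-yl]oxy}dimethylsilane; 6 2-(trimethylsilyl)ethyl (2E)-3-iodo-2-methylprop-2-enoate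
Product: 9 2-(trimethylsilyl)ethyl (2E,4Z,6S)-7-[(tert-butyldimethylsilyl)oxy]-4-ethyl-2,6-dimethylhepta-2,4-dienoate, via alkenyllithium 7 (not isolated), via alkenylzinc chloride 8 (not isolated)
Conditions: t-BuLi (2.1 equiv), Et2O, −78 °C; ZnCl2, THF, −78 to 0 °C; then 6, Pd(PPh3)4 (5 mol %), THF, rt
Reagents that add atoms: none
Why: Iodine–lithium exchange, transmetalation to zinc and Negishi coupling all proceed with retention at both alkenyl carbons, so the (2E,4Z)-dienoate follows from the two geometrically defined iodides.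

**Step 6**
Reactants: 9 2-(trimethylsilyl)ethyl (2E,4Z,6S)-7-[(tert-butyldimethylsilyl)oxy]-4-ethyl-2,6-dimethylhepta-2,4-dienoate
Product: 10 2-(trimethylsilyl)ethyl (2E,4Z,6S)-4-ethyl-7-hydroxy-2,6-dimethylhepta-2,4-dienoate
Conditions: CSA (cat.), MeOH/CH2Cl2, 0 °C
Reagents that add atoms: none
Why: Acid-catalysed methanolysis of the primary silyl ether, to which the 2-(trimethylsilyl)ethyl ester and the dienoate are inert.

**Step 7**
Reactants: 10 2-(trimethylsilyl)ethyl (2E,4Z,6S)-4-ethyl-7-hydroxy-2,6-dimethylhepta-2,4-dienoate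
Product: 11 2-(trimethylsilyl)ethyl (2E,4Z,6S)-4-ethyl-2,6-dimethyl-7-oxohepta-2,4-dienoate
Conditions: Dess–Martin periodinane, CH2Cl2, 0 °C; filtered through a short pad and used at once
Reagents that add atoms: none
Why: Dess–Martin oxidation without base, chosen because the hydrogen at C6 of 11 is both α to the formyl group and vinylogously activated by the dienoate.

**Step 8**
Reactants: 11 2-(trimethylsilyl)ethyl (2E,4Z,6S)-4-ethyl-2,6-dimethyl-7-oxohepta-2,4-dienoate
Product: 12 2-(trimethylsilyl)ethyl (2E,4Z,6S)-8,8-dibromo-4-ethyl-2,6-dimethylocta-2,4,7-trienoate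
Conditions: CBr4, PPh3, Zn dust, CH2Cl2, rt (ylide preformed); then 11, 0 °C
Reagents that add atoms: tetrabromomethane, BrC(Br)(Br)Br
Why: Ramirez dibromoolefination (first stage of the Corey–Fuchs sequence) under neutral conditions, so the labile centre C6 should survive, and the gem-dibromide is the handle for two successive stereospecific couplings.

**Step 9**
Reactants: 13 (2E)-3-phenylprop-2-enal
Product: 14 [(1E)-but-1-en-3-yn-1-yl]benzene
Conditions: TMSCHN2, n-BuLi, THF, −78 °C; then 13, −78 °C to rt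
Reagents that add atoms: (trimethylsilyl)diazomethane, C[Si](C)(C)C=[N+]=[N-]
Why: Colvin rearrangement, in which 1,2-addition, Peterson-type loss of silanolate, loss of N2 and a 1,2-hydrogen shift of the alkylidene carbene give the terminal alkyne without touching the (E)-styryl bond.

**Step 10**
Reactants: 14 [(1E)-but-1-en-3-yn-1-yl]benzene
Product: 15 2-[(1E,3E)-2-ethyl-4-phenylbuta-1,3-dien-1-yl]-4,4,5,5-tetramethyl-1,3,2-dioxaborolane
Conditions: CuCl (10 mol %), Xantphos (10 mol %), NaOt-Bu, B2pin2, EtI, THF, rt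
Reagents that add atoms: bis(pinacolato)diboron, CC1(C)OB(OC1(C)C)B1OC(C)(C)C(C)(C)O1; iodoethane, CCI
Why: Copper-catalysed carboboration of a terminal alkyne, in which syn borylcupration puts boron on the terminal carbon and copper next to the styryl group, and the alkenylcopper is ethylated with retention so that ethyl and boron end up cis.

**Step 11**
Reactants: 12 2-(trimethylsilyl)ethyl (2E,4Z,6S)-8,8-dibromo-4-ethyl-2,6-dimethylocta-2,4,7-trienoate; 15 2-[(1E,3E)-2-ethyl-4-phenylbuta-1,3-dien-1-yl]-4,4,5,5-tetramethyl-1,3,2-dioxaborolane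
Product: 16 2-(trimethylsilyl)ethyl (2E,4Z,6S,7Z,9E,11E)-8-bromo-4,10-diethyl-2,6-dimethyl-12-phenyldodeca-2,4,7,9,11-pentaenoate
Conditions: Pd(PPh3)4 (5 mol %), TlOEt, THF/H2O, rt
Reagents that add atoms: none
Why: trans-Selective Suzuki–Miyaura monocoupling of a 1,1-dibromoalkene, in which oxidative addition is faster at the C–Br bond trans to the C6 substituent, so the dienyl group enters trans to C6 and the (7Z)-bromide remains.

**Step 12**
Reactants: 16 2-(trimethylsilyl)ethyl (2E,4Z,6S,7Z,9E,11E)-8-bromo-4,10-diethyl-2,6-dimethyl-12-phenyldodeca-2,4,7,9,11-pentaenoate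
Product: 17 2-(trimethylsilyl)ethyl (2E,4Z,6R,7E,9E,11E)-4,8,10-triethyl-2,6-dimethyl-12-phenyldodeca-2,4,7,9,11-pentaenoate
Conditions: Et2Zn, Pd(t-Bu3P)2 (5 mol %), THF, 0 °C to rt
Reagents that add atoms: diethylzinc, CC[Zn]CC
Why: Negishi alkylation of the remaining alkenyl bromide, where the bulky electron-rich phosphine makes reductive elimination fast, the condition known to give retention (here the (7E) alkene with ethyl cis to C6) and to suppress β-hydride loss from the ethyl group.

**Step 13**
Reactants: 17 2-(trimethylsilyl)ethyl (2E,4Z,6R,7E,9E,11E)-4,8,10-triethyl-2,6-dimethyl-12-phenyldodeca-2,4,7,9,11-pentaenoate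
Product: 18 2-(trimethylsilyl)ethyl (1S,3aS,4S,5R,7aR)-3,5,7-triethyl-1,4-dimethyl-5-[(E)-2-phenylethenyl]-3a,4,5,7a-tetrahydro-1H-indene-4-carboxylate
Conditions: toluene (0.01 M), BHT (cat.), 100 °C, sealed tube, dark
Reagents that add atoms: none
Why: Thermal, concerted but asynchronous [4+2] cycloaddition of the ester-activated C2=C3 alkene of 17 onto its C7=C8–C9=C10 diene (chain numbering); the closest known reaction type is the type 1 intramolecular Diels–Alder reaction of 1,3,8-nonatrienes carrying a terminal acceptor, by which trans-fused hydrindene polyketides of this kind are thought to arise. The cyclopentene is closed by the C3–C7 bond (ring C3a–C7a) in a five-ring exo mode across the bridge C4=C5–C6, whose (4Z) geometry holds C3 and C6 cis, while the cyclohexene is the cycloaddition ring itself, completed by the C2–C10 bond (ring C4–C5) between the two fully substituted carbons. The quaternary pair C4/C5 and its relation to C3a and C7a follow from suprafacial addition to defined alkenes: the (2E) dienophile puts the ester cis to H-3a, and the (7E,9E) diene puts H-7a cis to the ethyl group on C5. The trans ring fusion follows from the endo orientation of the ester, which places the bridge exo. The diene face is chosen by the existing centre C6 (ring C1): allylic 1,3-strain with the ethyl group on C8 keeps H-6 in the diene plane, so the bridge reaches the diene on the face away from the methyl group and the 1-methyl ends up cis to H-7a. The step needs periselectivity (over the C9–C12 diene and over a 1,5-hydrogen shift in the (4Z)-dienoate) and endo selectivity, which should be secured by the short bridge that allows only five-ring closure, by high dilution and moderate temperature, and by the preference of the trisubstituted dienophile to keep its methyl group exo.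

**Step 14**
Reactants: 18 2-(trimethylsilyl)ethyl (1S,3aS,4S,5R,7aR)-3,5,7-triethyl-1,4-dimethyl-5-[(E)-2-phenylethenyl]-3a,4,5,7a-tetrahydro-1H-indene-4-carboxylate
Product: 19 (1S,3aS,4S,5R,7aR)-3,5,7-triethyl-1,4-dimethyl-5-[(E)-2-phenylethenyl]-3a,4,5,7a-tetrahydro-1H-indene-4-carboxylic acid
Conditions: TBAF, THF, rt; then cold dilute aqueous HCl
Reagents that add atoms: none
Why: Fluoride attacks silicon and the ester fragments to carboxylate, ethene and Me3SiF, so hindrance at C4 does not matter; no centre is epimerisable, and contact with acid is kept short to avoid lactonisation onto the alkenes.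

**Compound list**

1 | methyl (2R)-3-hydroxy-2-methylpropanoate | COC(=O)[C@H](C)CO | starting material
2 | methyl (2R)-3-[(tert-butyldimethylsilyl)oxy]-2-methylpropanoate | COC(=O)[C@H](C)CO[Si](C)(C)C(C)(C)C | intermediate
3 | (2R)-3-[(tert-butyldimethylsilyl)oxy]-2-methylpropanal | O=C[C@H](C)CO[Si](C)(C)C(C)(C)C | intermediate
4 | tert-butyl{[(2S,3Z)-4-iodo-2-methylhex-3-en-1-yl]oxy}dimethylsilane | CC/C(I)=C/[C@H](C)CO[Si](C)(C)C(C)(C)C | intermediate
5 | (2E)-3-iodo-2-methylprop-2-enoic acid | OC(=O)/C(C)=C/I | starting material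
6 | 2-(trimethylsilyl)ethyl (2E)-3-iodo-2-methylprop-2-enoate | C[Si](C)(C)CCOC(=O)/C(C)=C/I | intermediate
7 | alkenyllithium from 4 (lithium in place of iodine, cis to the stereocentre, 2S) | CC/C([Li])=C/[C@H](C)CO[Si](C)(C)C(C)(C)C | intermediate
8 | alkenylzinc chloride from 7 (ZnCl in place of lithium, geometry retained) | CC/C([Zn]Cl)=C/[C@H](C)CO[Si](C)(C)C(C)(C)C | intermediate
9 | 2-(trimethylsilyl)ethyl (2E,4Z,6S)-7-[(tert-butyldimethylsilyl)oxy]-4-ethyl-2,6-dimethylhepta-2,4-dienoate | C[Si](C)(C)CCOC(=O)/C(C)=C/C(CC)=C\[C@H](C)CO[Si](C)(C)C(C)(C)C | intermediate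
10 | 2-(trimethylsilyl)ethyl (2E,4Z,6S)-4-ethyl-7-hydroxy-2,6-dimethylhepta-2,4-dienoate | C[Si](C)(C)CCOC(=O)/C(C)=C/C(CC)=C\[C@H](C)CO | intermediate
11 | 2-(trimethylsilyl)ethyl (2E,4Z,6S)-4-ethyl-2,6-dimethyl-7-oxohepta-2,4-dienoate | C[Si](C)(C)CCOC(=O)/C(C)=C/C(CC)=C\[C@H](C)C=O | intermediate
12 | 2-(trimethylsilyl)ethyl (2E,4Z,6S)-8,8-dibromo-4-ethyl-2,6-dimethylocta-2,4,7-trienoate | C[Si](C)(C)CCOC(=O)/C(C)=C/C(CC)=C\[C@H](C)C=C(Br)Br | intermediate
13 | (2E)-3-phenylprop-2-enal | O=C/C=C/c1ccccc1 | starting material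
14 | [(1E)-but-1-en-3-yn-1-yl]benzene | C#C/C=C/c1ccccc1 | intermediate
15 | 2-[(1E,3E)-2-ethyl-4-phenylbuta-1,3-dien-1-yl]-4,4,5,5-tetramethyl-1,3,2-dioxaborolane | CC/C(/C=C/c1ccccc1)=C\B1OC(C)(C)C(C)(C)O1 | intermediate
16 | 2-(trimethylsilyl)ethyl (2E,4Z,6S,7Z,9E,11E)-8-bromo-4,10-diethyl-2,6-dimethyl-12-phenyldodeca-2,4,7,9,11-pentaenoate | C[Si](C)(C)CCOC(=O)/C(C)=C/C(CC)=C\[C@H](C)/C=C(Br)/C=C(CC)/C=C/c1ccccc1 | intermediate
17 | 2-(trimethylsilyl)ethyl (2E,4Z,6R,7E,9E,11E)-4,8,10-triethyl-2,6-dimethyl-12-phenyldodeca-2,4,7,9,11-pentaenoate | C[Si](C)(C)CCOC(=O)/C(C)=C/C(CC)=C\[C@H](C)/C=C(CC)/C=C(CC)/C=C/c1ccccc1 | intermediate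
18 | 2-(trimethylsilyl)ethyl (1S,3aS,4S,5R,7aR)-3,5,7-triethyl-1,4-dimethyl-5-[(E)-2-phenylethenyl]-3a,4,5,7a-tetrahydro-1H-indene-4-carboxylate | CCC1=C[C@](/C=C/c2ccccc2)(CC)[C@@](C)(C(=O)OCC[Si](C)(C)C)[C@@H]2C(CC)=C[C@H](C)[C@@H]12 | intermediate
19 | (1S,3aS,4S,5R,7aR)-3,5,7-triethyl-1,4-dimethyl-5-[(E)-2-phenylethenyl]-3a,4,5,7a-tetrahydro-1H-indene-4-carboxylic acid | CCC1=C[C@](/C=C/c2ccccc2)(CC)[C@@](C)(C(=O)O)[C@@H]2C(CC)=C[C@H](C)[C@@H]12 | target

**Totals**

Total step count: 14.
Longest linear sequence: 11 steps (1, 2, 3, 5, 6, 7, 8, 11, 12, 13, 14) from compound 1.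

**Steps most likely to fail**

Step 13. The thermal window may be too narrow: a 1,5-hydrogen shift within the (4Z)-dienoate, or erosion of the endo preference, may compete with the cycloaddition. The fallback raises the dienophile to the aldehyde level, where the cycloaddition should run cold under Lewis-acid activation; it sets out from 17 and comes back to the route at 19. Reduction of 17 with DIBAL-H (CH2Cl2, −78 °C) should give (2E,4Z,6R,7E,9E,11E)-4,8,10-triethyl-2,6-dimethyl-12-phenyldodeca-2,4,7,9,11-pentaen-1-ol F1. Oxidation with MnO2 (CH2Cl2, rt) should give (2E,4Z,6R,7E,9E,11E)-4,8,10-triethyl-2,6-dimethyl-12-phenyldodeca-2,4,7,9,11-pentaenal F2. With Me2AlCl (CH2Cl2, −78 °C) this should cyclise through the same endo transition state to (1S,3aS,4S,5R,7aR)-3,5,7-triethyl-1,4-dimethyl-5-[(E)-2-phenylethenyl]-3a,4,5,7a-tetrahydro-1H-indene-4-carbaldehyde F3. Pinnick oxidation (NaClO2, NaH2PO4, 2-methylbut-2-ene, t-BuOH/H2O) then gives 19.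

Step 7 (carried into step 8). Configuration at C6 may be lost by enolisation of the doubly activated α-position of 11, or the C4=C5 bond may drift into conjugation with the formyl group. The fallback builds the two arms in the reverse order, so that the formyl group never stands next to a centre that is also activated by the dienoate. Because the ester carbon then becomes the triene arm, the enantiomeric commercial ester, methyl (2S)-3-hydroxy-2-methylpropanoate, replaces 1. The fallback sets out from 15 and 6 and comes back to the route at 17.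
- Silylation and DIBAL-H reduction as in steps 1 and 2 should give methyl (2S)-3-[(tert-butyldimethylsilyl)oxy]-2-methylpropanoate F4 and (2S)-3-[(tert-butyldimethylsilyl)oxy]-2-methylpropanal F5.
- Ramirez olefination (CBr4, PPh3, Zn) should give tert-butyl{[(2R)-4,4-dibromo-2-methylbut-3-en-1-yl]oxy}dimethylsilane F6.
- trans-Selective Suzuki coupling with 15 (Pd(PPh3)4, TlOEt) should give tert-butyl{[(2R,3Z,5E,7E)-4-bromo-6-ethyl-2-methyl-8-phenylocta-3,5,7-trien-1-yl]oxy}dimethylsilane F7.
- Negishi ethylation (Et2Zn, Pd(t-Bu3P)2) should give tert-butyl{[(2R,3E,5E,7E)-4,6-diethyl-2-methyl-8-phenylocta-3,5,7-trien-1-yl]oxy}dimethylsilane F8.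
- TBAF should give (2R,3E,5E,7E)-4,6-diethyl-2-methyl-8-phenylocta-3,5,7-trien-1-ol F9.
- Dess–Martin oxidation should give (2R,3E,5E,7E)-4,6-diethyl-2-methyl-8-phenylocta-3,5,7-trienal F10, whose α-hydrogen is only allylic.
- Stork–Zhao olefination as in step 3 should give [(1E,3E,5E,7R,8Z)-3,5-diethyl-9-iodo-7-methylundeca-1,3,5,8-tetraen-1-yl]benzene F11.
- Iodine–lithium exchange (t-BuLi, Et2O, −78 °C) gives the alkenyllithium from this iodide F12, ZnCl2 gives the alkenylzinc chloride F13, and Negishi coupling with 6 (Pd(PPh3)4, THF, rt) delivers 17.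

Step 10. Capture of the alkenylcopper by iodoethane may be slower than its protonation, or borylcupration may stray to the conjugated alkene, so that the ethyl group is missing or misplaced. The fallback adds the ethyl group first by stoichiometric carbometalation and brings in boron afterwards; it sets out from 14 and comes back to the route at 15. Normant carbocupration (EtMgBr, CuBr·SMe2, Et2O, −45 to −25 °C) should add ethyl and copper syn across the triple bond to give [(1E,3E)-2-ethyl-4-phenylbuta-1,3-dien-1-yl]copper F14. Iodinolysis (I2, −40 °C) should give [(1E,3E)-3-ethyl-4-iodobuta-1,3-dien-1-yl]benzene F15. Miyaura borylation (B2pin2, PdCl2(PPh3)2, PPh3, KOPh, toluene, 50 °C) then gives 15.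

**Further compounds**

F1 | step 13 | (2E,4Z,6R,7E,9E,11E)-4,8,10-triethyl-2,6-dimethyl-12-phenyldodeca-2,4,7,9,11-pentaen-1-ol | OC/C(C)=C/C(CC)=C\[C@H](C)/C=C(CC)/C=C(CC)/C=C/c1ccccc1
F2 | step 13 | (2E,4Z,6R,7E,9E,11E)-4,8,10-triethyl-2,6-dimethyl-12-phenyldodeca-2,4,7,9,11-pentaenal | O=C/C(C)=C/C(CC)=C\[C@H](C)/C=C(CC)/C=C(CC)/C=C/c1ccccc1
F3 | step 13 | (1S,3aS,4S,5R,7aR)-3,5,7-triethyl-1,4-dimethyl-5-[(E)-2-phenylethenyl]-3a,4,5,7a-tetrahydro-1H-indene-4-carbaldehyde | CCC1=C[C@](/C=C/c2ccccc2)(CC)[C@@](C)(C=O)[C@@H]2C(CC)=C[C@H](C)[C@@H]12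
F4 | step 7 | methyl (2S)-3-[(tert-butyldimethylsilyl)oxy]-2-methylpropanoate | COC(=O)[C@@H](C)CO[Si](C)(C)C(C)(C)C
F5 | step 7 | (2S)-3-[(tert-butyldimethylsilyl)oxy]-2-methylpropanal | O=C[C@@H](C)CO[Si](C)(C)C(C)(C)C
F6 | step 7 | tert-butyl{[(2R)-4,4-dibromo-2-methylbut-3-en-1-yl]oxy}dimethylsilane | BrC(Br)=C[C@@H](C)CO[Si](C)(C)C(C)(C)C
F7 | step 7 | tert-butyl{[(2R,3Z,5E,7E)-4-bromo-6-ethyl-2-methyl-8-phenylocta-3,5,7-trien-1-yl]oxy}dimethylsilane | CC(C)(C)[Si](C)(C)OC[C@H](C)/C=C(Br)/C=C(CC)/C=C/c1ccccc1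
F8 | step 7 | tert-butyl{[(2R,3E,5E,7E)-4,6-diethyl-2-methyl-8-phenylocta-3,5,7-trien-1-yl]oxy}dimethylsilane | CC(C)(C)[Si](C)(C)OC[C@H](C)/C=C(CC)/C=C(CC)/C=C/c1ccccc1
F9 | step 7 | (2R,3E,5E,7E)-4,6-diethyl-2-methyl-8-phenylocta-3,5,7-trien-1-ol | OC[C@H](C)/C=C(CC)/C=C(CC)/C=C/c1ccccc1
F10 | step 7 | (2R,3E,5E,7E)-4,6-diethyl-2-methyl-8-phenylocta-3,5,7-trienal | O=C[C@H](C)/C=C(CC)/C=C(CC)/C=C/c1ccccc1
F11 | step 7 | [(1E,3E,5E,7R,8Z)-3,5-diethyl-9-iodo-7-methylundeca-1,3,5,8-tetraen-1-yl]benzene | CC/C(I)=C/[C@H](C)/C=C(CC)/C=C(CC)/C=C/c1ccccc1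
F12 | step 7 | alkenyllithium from F11 (lithium in place of iodine, geometry retained) | CC/C([Li])=C/[C@H](C)/C=C(CC)/C=C(CC)/C=C/c1ccccc1
F13 | step 7 | alkenylzinc chloride from F12 (ZnCl in place of lithium, geometry retained) | CC/C([Zn]Cl)=C/[C@H](C)/C=C(CC)/C=C(CC)/C=C/c1ccccc1
F14 | step 10 | [(1E,3E)-2-ethyl-4-phenylbuta-1,3-dien-1-yl]copper | CC/C(/C=C/c1ccccc1)=C\[Cu]
F15 | step 10 | [(1E,3E)-3-ethyl-4-iodobuta-1,3-dien-1-yl]benzene | CC/C(/C=C/c1ccccc1)=C\I
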